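**Retrosynthetic overview**
1. Target 24 ⇐ diester 23 (saponification) ⇐ 22 (dehydration of a 1-hydroxyethyl group to the vinyl group) ⇐ 21 (ozonolysis turns an allyl group into CH2CO2Me and a 1,1-dimethylallyl group into CMe2CO2Me).
2. Pyran ring (formed last) ⇐ 6-exo opening of a (2S,3S)-epoxide at its tertiary carbon by the C8 tertiary alcohol; that alcohol ⇐ MeLi addition to cyclohexanone 19.
3. Key disconnection: 19 ⇐ enone 9 (fragment 1) + Me2CuLi + epoxy alcohol 16 as its triflate (fragment 2), a one-pot conjugate methylation/enolate alkylation that forms C10–CH3 and C9–C11.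
4. Fragment 1 (the carbocycle, formed first) ⇐ organocatalytic Michael/aldol annulation of 3,3-dimethylpent-4-enal with methyl vinyl ketone, then conjugate allylation and Saegusa oxidation; fragment 2 ⇐ but-3-yn-1-ol by carboalumination, methylation and Shi epoxidation.
5. Ring order: carbocycle (step 3), then tetrahydropyran (step 12).

Assumption: the SMILES is taken literally, so the CMe2CO2H arm is cis to the CH2CO2H arm and trans to the neighbouring ring methyl; locants C1–C20 below follow labdane numbering (C5, C8, C9, C10 in the carbocycle, C13 the vinyl-bearing carbon).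

**Fragment 1**

Step 1
Reactants: 1 3-methylbut-2-en-1-ol; 2 ethoxyethene
Product: 4 3,3-dimethylpent-4-enal, via prenyl vinyl ether 3 (not isolated)
Conditions: 2 (excess), Hg(OAc)2 (5 mol %), reflux; evaporate; neat, 130 °C, sealed tube
Reagents that add atoms: none
Why: Transvinylation gives the allyl vinyl ether, whose thermal [3,3] Claisen rearrangement delivers the aldehyde with the CMe2 unit (future C4) in place; no stereocentre is formed.

Step 2
Reactants: 4 3,3-dimethylpent-4-enal; 5 but-3-en-2-one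
Product: 6 (2R)-2-(2-methylbut-3-en-2-yl)-5-oxohexanal
Conditions: (R)-α,α-diphenylprolinol trimethylsilyl ether (10 mol %), ethyl 3,4-dihydroxybenzoate (20 mol %), neat, 4 °C
Reagents that add atoms: none
Why: Enamine-mediated asymmetric Michael addition (Jørgensen–Hayashi catalysis) in which the diarylprolinol ether shields one enamine face, so the enone adds to the open face and sets C5.

Step 3
Reactants: 6 (2R)-2-(2-methylbut-3-en-2-yl)-5-oxohexanal
Product: 7 (4S)-4-(2-methylbut-3-en-2-yl)cyclohex-2-en-1-one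
Conditions: LiOH·H2O (0.3 equiv), i-PrOH, 23 °C
Reagents that add atoms: none
Why: Intramolecular aldol condensation (the ring-closing half of a Robinson annulation) forms the carbocycle under base mild enough to leave the C5 centre untouched.

Step 4
Reactants: 7 (4S)-4-(2-methylbut-3-en-2-yl)cyclohex-2-en-1-one
Product: 8 trimethyl{[(3R,4S)-4-(2-methylbut-3-en-2-yl)-3-(prop-2-en-1-yl)cyclohex-1-en-1-yl]oxy}silane
Conditions: allylmagnesium bromide, CuBr·SMe2 (20 mol %), Me3SiCl, THF, −78 °C; Et3N, pentane work-up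
Reagents that add atoms: allylmagnesium bromide C=CC[Mg]Br; chlorotrimethylsilane C[Si](C)(C)Cl
Why: Copper-catalysed 1,4-addition with in situ O-silylation gives the regiodefined enol silane, the allyl group entering trans to the bulky C5 substituent (this new centre is erased in step 5).

Step 5
Reactants: 8 trimethyl{[(3R,4S)-4-(2-methylbut-3-en-2-yl)-3-(prop-2-en-1-yl)cyclohex-1-en-1-yl]oxy}silane
Product: 9 (4R)-4-(2-methylbut-3-en-2-yl)-3-(prop-2-en-1-yl)cyclohex-2-en-1-one
Conditions: Pd(OAc)2 (1.05 equiv), MeCN, 23 °C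
Reagents that add atoms: none
Why: Saegusa–Ito oxidation, in which the palladium enolate loses the only β-hydrogen (at C10) to restore the enone with the allyl group on the β-carbon; C5 is not touched.

**Fragment 2**

Step 6
Reactants: 10 but-3-yn-1-ol
Product: 11 tert-butyl(but-3-yn-1-yloxy)dimethylsilane
Conditions: t-BuMe2SiCl, imidazole, DMF, 23 °C
Reagents that add atoms: tert-butyl(chloro)dimethylsilane CC(C)(C)[Si](C)(C)Cl
Why: Standard silyl protection keeps the later epoxy alcohol out of the aqueous, basic Shi medium and prevents tetrahydrofuran formation.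

Step 7
Reactants: 11 tert-butyl(but-3-yn-1-yloxy)dimethylsilane
Product: 13 tert-butyl{[(3E)-4-iodo-3-methylbut-3-en-1-yl]oxy}dimethylsilane, via alkenylalane 12 (not isolated)
Conditions: Me3Al (2.2 equiv), Cp2ZrCl2 (25 mol %), CH2Cl2, 0 to 23 °C; then I2, THF, −30 to 0 °C
Reagents that add atoms: trimethylaluminium C[Al](C)C; iodine II
Why: Negishi zirconium-catalysed carboalumination adds Me and Al syn across the alkyne (Me to the internal carbon) and iodinolysis proceeds with retention, fixing the E geometry.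

Step 8
Reactants: 13 tert-butyl{[(3E)-4-iodo-3-methylbut-3-en-1-yl]oxy}dimethylsilane
Product: 14 tert-butyldimethyl{[(3E)-3-methylpent-3-en-1-yl]oxy}silane
Conditions: MeZnCl (1.5 equiv), Pd(PPh3)4 (3 mol %), THF, 23 to 45 °C
Reagents that add atoms: methylzinc chloride C[Zn]Cl
Why: Negishi cross-coupling replaces iodine by methyl with retention of alkene geometry, giving the E-trisubstituted alkene.

Step 9
Reactants: 14 tert-butyldimethyl{[(3E)-3-methylpent-3-en-1-yl]oxy}silane
Product: 15 tert-butyl{2-[(2S,3S)-2,3-dimethyloxiran-2-yl]ethoxy}dimethylsilane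
Conditions: ent-Shi ketone (L-fructose-derived, 30 mol %), Oxone (2KHSO5·KHSO4·K2SO4), K2CO3, Bu4NHSO4, MeCN/(MeO)2CH2/aq. Na2B4O7 buffer, 0 °C
Reagents that add atoms: potassium peroxymonosulfate (KHSO5, active part of Oxone) [K+].[O-]S(=O)(=O)OO
Why: Shi asymmetric epoxidation through the spiro dioxirane transition state; the L-fructose-derived ketone gives the (2S,3S)-epoxide (the D-fructose ketone gives R,R), which sets the C13 precursor centre.

Step 10
Reactants: 15 tert-butyl{2-[(2S,3S)-2,3-dimethyloxiran-2-yl]ethoxy}dimethylsilane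
Product: 16 2-[(2S,3S)-2,3-dimethyloxiran-2-yl]ethan-1-ol
Conditions: Bu4NF, THF, 0 °C
Reagents that add atoms: none
Why: Fluoride desilylation under non-acidic conditions leaves the epoxide intact.

**Coupling and endgame**

Step 11
Reactants: 9 (4R)-4-(2-methylbut-3-en-2-yl)-3-(prop-2-en-1-yl)cyclohex-2-en-1-one; 16 2-[(2S,3S)-2,3-dimethyloxiran-2-yl]ethan-1-ol
Product: 19 (2R,3S,4R)-2-{2-[(2S,3S)-2,3-dimethyloxiran-2-yl]ethyl}-3-methyl-4-(2-methylbut-3-en-2-yl)-3-(prop-2-en-1-yl)cyclohexan-1-one, via primary triflate 17 (not isolated), via lithium enolate 18 (not isolated)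
Conditions: 16, (CF3SO2)2O, 2,6-di-tert-butylpyridine, CH2Cl2, −78 °C (gives 17); 9, Me2CuLi (1.05 equiv, from MeLi and CuI), Et2O, −40 to 0 °C (gives 18); then 17 in THF, −78 to −20 °C
Reagents that add atoms: lithium dimethylcuprate [Li+].C[Cu-]C
Why: Conjugate addition of the cuprate anti to the pseudoaxial C5 substituent sets C10 (methyl trans to the dimethylallyl arm), and the regiodefined enolate is then alkylated (SN2) axially on the β face, anti to the now axial allyl group, which sets C9.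

Step 12
Reactants: 19 (2R,3S,4R)-2-{2-[(2S,3S)-2,3-dimethyloxiran-2-yl]ethyl}-3-methyl-4-(2-methylbut-3-en-2-yl)-3-(prop-2-en-1-yl)cyclohexan-1-one
Product: 21 (1S)-1-[(2R,4aR,5S,6R,8aR)-2,5,8a-trimethyl-6-(2-methylbut-3-en-2-yl)-5-(prop-2-en-1-yl)octahydro-2H-chromen-2-yl]ethan-1-ol, via tertiary alcohol 20 (not isolated)
Conditions: MeLi, Et2O/THF, −78 °C; AcOH (1 equiv); solvent switch; CSA (20 mol %), CH2Cl2, 0 to 35 °C
Reagents that add atoms: methyllithium [Li]C
Why: MeLi attacks the C8 ketone equatorially from the β face because the axial C10 allyl group blocks the α trajectory (Me β, O α), and the acid-catalysed 6-exo epoxide opening by that tertiary alcohol proceeds with inversion at the tertiary carbon to give 13R.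

Step 13
Reactants: 21 (1S)-1-[(2R,4aR,5S,6R,8aR)-2,5,8a-trimethyl-6-(2-methylbut-3-en-2-yl)-5-(prop-2-en-1-yl)octahydro-2H-chromen-2-yl]ethan-1-ol
Product: 22 methyl 2-[(2R,4aR,5S,6S,8aR)-2-[(1S)-1-hydroxyethyl]-5-(2-methoxy-2-oxoethyl)-2,5,8a-trimethyloctahydro-2H-chromen-6-yl]-2-methylpropanoate
Conditions: O3, NaOH (2.5 M in MeOH), CH2Cl2, −78 °C
Reagents that add atoms: ozone [O-][O+]=O; methanol CO
Why: Marshall ozonolysis in methanolic NaOH converts both terminal alkenes directly into methyl esters (each loses its CH2 terminus), unmasking the two acid arms without touching any stereocentre.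

Step 14
Reactants: 22 methyl 2-[(2R,4aR,5S,6S,8aR)-2-[(1S)-1-hydroxyethyl]-5-(2-methoxy-2-oxoethyl)-2,5,8a-trimethyloctahydro-2H-chromen-6-yl]-2-methylpropanoate
Product: 23 methyl 2-[(2R,4aR,5S,6S,8aR)-2-ethenyl-5-(2-methoxy-2-oxoethyl)-2,5,8a-trimethyloctahydro-2H-chromen-6-yl]-2-methylpropanoate
Conditions: Burgess reagent (MeO2CN(−)SO2N(+)Et3), toluene, 70 °C
Reagents that add atoms: none
Why: Burgess dehydration (syn elimination of the sulfamate) can only take a hydrogen from the methyl group because C13 is quaternary, so the vinyl group is the sole alkene possible.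

Step 15
Reactants: 23 methyl 2-[(2R,4aR,5S,6S,8aR)-2-ethenyl-5-(2-methoxy-2-oxoethyl)-2,5,8a-trimethyloctahydro-2H-chromen-6-yl]-2-methylpropanoate
Product: 24 2-[(2R,4aR,5S,6S,8aR)-5-(carboxymethyl)-2-ethenyl-2,5,8a-trimethyloctahydro-2H-chromen-6-yl]-2-methylpropanoic acid
Conditions: KOH (excess), MeOH/H2O, 90 °C; then 1 M HCl to pH 3, 0 °C
Reagents that add atoms: potassium hydroxide [K+].[OH-]
Why: Saponification under forcing basic conditions cleaves both esters (the α,α-dimethyl ester is slow), and the ether, the vinyl group and all stereocentres are base-stable.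

**Compound list**
1 | 3-methylbut-2-en-1-ol | CC(C)=CCO | starting material
2 | ethoxyethene | C=COCC | starting material
3 | 3-methyl-1-(ethenyloxy)but-2-ene | CC(C)=CCOC=C | intermediate
4 | 3,3-dimethylpent-4-enal | C=CC(C)(C)CC=O | intermediate
5 | but-3-en-2-one | CC(=O)C=C | starting material
6 | (2R)-2-(2-methylbut-3-en-2-yl)-5-oxohexanal | O=C[C@@H](C(C)(C)C=C)CCC(C)=O | intermediate
7 | (4S)-4-(2-methylbut-3-en-2-yl)cyclohex-2-en-1-one | O=C1C=C[C@@H](C(C)(C)C=C)CC1 | intermediate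
8 | trimethyl{[(3R,4S)-4-(2-methylbut-3-en-2-yl)-3-(prop-2-en-1-yl)cyclohex-1-en-1-yl]oxy}silane | C[Si](C)(C)OC1=C[C@H](CC=C)[C@@H](C(C)(C)C=C)CC1 | intermediate
9 | (4R)-4-(2-methylbut-3-en-2-yl)-3-(prop-2-en-1-yl)cyclohex-2-en-1-one | O=C1C=C(CC=C)[C@@H](C(C)(C)C=C)CC1 | intermediate
10 | but-3-yn-1-ol | C#CCCO | starting material
11 | tert-butyl(but-3-yn-1-yloxy)dimethylsilane | C#CCCO[Si](C)(C)C(C)(C)C | intermediate
12 | [(1E)-4-{[tert-butyl(dimethyl)silyl]oxy}-2-methylbut-1-en-1-yl]dimethylaluminium | C[Al](C)/C=C(\C)CCO[Si](C)(C)C(C)(C)C | intermediate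
13 | tert-butyl{[(3E)-4-iodo-3-methylbut-3-en-1-yl]oxy}dimethylsilane | I/C=C(\C)CCO[Si](C)(C)C(C)(C)C | intermediate
14 | tert-butyldimethyl{[(3E)-3-methylpent-3-en-1-yl]oxy}silane | C/C=C(\C)CCO[Si](C)(C)C(C)(C)C | intermediate
15 | tert-butyl{2-[(2S,3S)-2,3-dimethyloxiran-2-yl]ethoxy}dimethylsilane | C[C@@H]1O[C@@]1(C)CCO[Si](C)(C)C(C)(C)C | intermediate
16 | 2-[(2S,3S)-2,3-dimethyloxiran-2-yl]ethan-1-ol | C[C@@H]1O[C@@]1(C)CCO | intermediate
17 | 2-[(2S,3S)-2,3-dimethyloxiran-2-yl]ethyl trifluoromethanesulfonate | C[C@@H]1O[C@@]1(C)CCOS(=O)(=O)C(F)(F)F | intermediate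
18 | lithium (3S,4R)-3-methyl-4-(2-methylbut-3-en-2-yl)-3-(prop-2-en-1-yl)cyclohex-1-en-1-olate | [Li+].[O-]C1=C[C@@](C)(CC=C)[C@@H](C(C)(C)C=C)CC1 | intermediate
19 | (2R,3S,4R)-2-{2-[(2S,3S)-2,3-dimethyloxiran-2-yl]ethyl}-3-methyl-4-(2-methylbut-3-en-2-yl)-3-(prop-2-en-1-yl)cyclohexan-1-one | C[C@@H]1O[C@@]1(C)CC[C@@H]2[C@@](C)(CC=C)[C@@H](C(C)(C)C=C)CCC2=O | intermediate
20 | (1R,2R,3S,4R)-2-{2-[(2S,3S)-2,3-dimethyloxiran-2-yl]ethyl}-1,3-dimethyl-4-(2-methylbut-3-en-2-yl)-3-(prop-2-en-1-yl)cyclohexan-1-ol | C[C@@H]1O[C@@]1(C)CC[C@@H]2[C@@](C)(CC=C)[C@@H](C(C)(C)C=C)CC[C@@]2(C)O | intermediate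
21 | (1S)-1-[(2R,4aR,5S,6R,8aR)-2,5,8a-trimethyl-6-(2-methylbut-3-en-2-yl)-5-(prop-2-en-1-yl)octahydro-2H-chromen-2-yl]ethan-1-ol | C[C@H](O)[C@@]1(C)CC[C@@H]2[C@@](C)(CC=C)[C@@H](C(C)(C)C=C)CC[C@@]2(C)O1 | intermediate
22 | methyl 2-[(2R,4aR,5S,6S,8aR)-2-[(1S)-1-hydroxyethyl]-5-(2-methoxy-2-oxoethyl)-2,5,8a-trimethyloctahydro-2H-chromen-6-yl]-2-methylpropanoate | C[C@H](O)[C@@]1(C)CC[C@@H]2[C@@](C)(CC(=O)OC)[C@@H](C(C)(C)C(=O)OC)CC[C@@]2(C)O1 | intermediate
23 | methyl 2-[(2R,4aR,5S,6S,8aR)-2-ethenyl-5-(2-methoxy-2-oxoethyl)-2,5,8a-trimethyloctahydro-2H-chromen-6-yl]-2-methylpropanoate | C=C[C@@]1(C)CC[C@@H]2[C@@](C)(CC(=O)OC)[C@@H](C(C)(C)C(=O)OC)CC[C@@]2(C)O1 | intermediate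
24 | 2-[(2R,4aR,5S,6S,8aR)-5-(carboxymethyl)-2-ethenyl-2,5,8a-trimethyloctahydro-2H-chromen-6-yl]-2-methylpropanoic acid | C=C[C@@]1(C)CC[C@@H]2[C@@](C)(CC(=O)O)[C@@H](C(C)(C)C(=O)O)CC[C@@]2(C)O1 | target

**Totals**
Total steps: 15. Longest linear sequence: 10 steps (1–5 then 11–15; the line 6–10 then 11–15 is equally long).

**Three steps most likely to fail**

Step 11. The enolate is hindered (next to the new quaternary C10) and the electrophile is not allylic, so O-alkylation, proton transfer with loss of the C9 configuration, or attack of residual cuprate on the triflate may dominate. The fallback reverses the polarity of the C9–C11 bond formation; it sets out from 9 and 16 and comes back at 19. Enolate 18 (from 9 and Me2CuLi as before) is quenched with N-bromosuccinimide to give (2R,3S,4R)-2-bromo-3-methyl-4-(2-methylbut-3-en-2-yl)-3-(prop-2-en-1-yl)cyclohexan-1-one F1. Alcohol 16 is converted with I2, PPh3 and imidazole into (2S,3S)-2-(2-iodoethyl)-2,3-dimethyloxirane F2 and then with Zn dust and LiCl in THF into {2-[(2S,3S)-2,3-dimethyloxiran-2-yl]ethyl}(iodo)zinc F3. A Negishi coupling of F1 with F3, catalysed by NiCl2·glyme and a pybox ligand in DMA at 0 °C, joins them through a C9 radical that should be captured on the less hindered β face, giving 19.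

Step 12. The trans-fused pyran can close only from the less favoured chair of the carbocycle (C5 side chain axial, two syn-axial methyls), so epoxide rearrangement or elimination may outrun cyclisation. The fallback ties the two side arms into a ring before cyclising; it sets out from 20 (isolated after the MeLi addition) and comes back at 22. Ring-closing metathesis (second-generation Grubbs catalyst, CH2Cl2, 40 °C) joins the allyl and dimethylallyl arms into ring A and gives (1R,2R,4aR,8aS)-1-{2-[(2S,3S)-2,3-dimethyloxiran-2-yl]ethyl}-2,5,5,8a-tetramethyl-1,2,3,4,4a,5,8,8a-octahydronaphthalen-2-ol F4. In this cis-fused octalin the conformer needed for closure is an ordinary chair–chair form, so CSA in CH2Cl2 should give (1S)-1-[(3R,4aR,6aR,10aS,10bR)-3,4a,7,7,10a-pentamethyl-2,3,4a,5,6,6a,7,10,10a,10b-decahydro-1H-benzo[f]chromen-3-yl]ethan-1-ol F5. Ozonolysis in methanolic NaOH as in step 13 then cuts the ring A alkene into the two methyl esters of 22.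

Step 14. The carbinol is secondary, neopentyl-like and next to the ether oxygen, so the sulfamate may ionise and rearrange instead of eliminating. The fallback makes the vinyl group by reduction of an enol triflate; it sets out from 22 and comes back at 23. Dess–Martin oxidation gives methyl 2-[(2R,4aR,5S,6S,8aR)-2-acetyl-5-(2-methoxy-2-oxoethyl)-2,5,8a-trimethyloctahydro-2H-chromen-6-yl]-2-methylpropanoate F6. KN(SiMe3)2 and PhN(SO2CF3)2 in THF at −78 °C convert the more acidic methyl ketone into methyl 2-[(2R,4aR,5S,6S,8aR)-5-(2-methoxy-2-oxoethyl)-2,5,8a-trimethyl-2-{1-[(trifluoromethanesulfonyl)oxy]ethenyl}octahydro-2H-chromen-6-yl]-2-methylpropanoate F7. Pd(OAc)2/PPh3 with Bu3N and HCO2H in DMF at 60 °C replaces the triflate by hydrogen and gives 23.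

**Further compounds**
F1 | step 11 | (2R,3S,4R)-2-bromo-3-methyl-4-(2-methylbut-3-en-2-yl)-3-(prop-2-en-1-yl)cyclohexan-1-one | Br[C@@H]1[C@@](C)(CC=C)[C@@H](C(C)(C)C=C)CCC1=O
F2 | step 11 | (2S,3S)-2-(2-iodoethyl)-2,3-dimethyloxirane | C[C@@H]1O[C@@]1(C)CCI
F3 | step 11 | {2-[(2S,3S)-2,3-dimethyloxiran-2-yl]ethyl}(iodo)zinc | C[C@@H]1O[C@@]1(C)CC[Zn]I
F4 | step 12 | (1R,2R,4aR,8aS)-1-{2-[(2S,3S)-2,3-dimethyloxiran-2-yl]ethyl}-2,5,5,8a-tetramethyl-1,2,3,4,4a,5,8,8a-octahydronaphthalen-2-ol | C[C@@H]1O[C@@]1(C)CC[C@@H]2[C@@]3(C)CC=CC(C)(C)[C@H]3CC[C@@]2(C)O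
F5 | step 12 | (1S)-1-[(3R,4aR,6aR,10aS,10bR)-3,4a,7,7,10a-pentamethyl-2,3,4a,5,6,6a,7,10,10a,10b-decahydro-1H-benzo[f]chromen-3-yl]ethan-1-ol | C[C@H](O)[C@@]1(C)CC[C@@H]2[C@@]3(C)CC=CC(C)(C)[C@H]3CC[C@@]2(C)O1
F6 | step 14 | methyl 2-[(2R,4aR,5S,6S,8aR)-2-acetyl-5-(2-methoxy-2-oxoethyl)-2,5,8a-trimethyloctahydro-2H-chromen-6-yl]-2-methylpropanoate | CC(=O)[C@@]1(C)CC[C@@H]2[C@@](C)(CC(=O)OC)[C@@H](C(C)(C)C(=O)OC)CC[C@@]2(C)O1
F7 | step 14 | methyl 2-[(2R,4aR,5S,6S,8aR)-5-(2-methoxy-2-oxoethyl)-2,5,8a-trimethyl-2-{1-[(trifluoromethanesulfonyl)oxy]ethenyl}octahydro-2H-chromen-6-yl]-2-methylpropanoate | C=C(OS(=O)(=O)C(F)(F)F)[C@@]1(C)CC[C@@H]2[C@@](C)(CC(=O)OC)[C@@H](C(C)(C)C(=O)OC)CC[C@@]2(C)O1
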